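**Strategy.** The oxolane ring (O1, C2–C5) carries a CH2O group on C3, next to the aryl-bearing C2–O1 unit. At the aldehyde level this is an aldol pattern, so C2–C3 is the bond to disconnect. Moving C2 from C3 onto the formyl oxygen gives a seven-membered cyclic vinyl acetal, a 2-aryl-5-benzyl-4,5-dihydro-1,3-dioxepine whose only controlling stereocentre is C5. Its Lewis acid induced [1,3] O-to-C shift contracts seven ring atoms to five, forms C2–C3, sets C2 and C3 from that centre and releases the C3 formyl group in one operation. The precursor comes from vanillin, cis-butenediol and an asymmetric benzylic Heck reaction. C3 is then equilibrated, and the caffeate is attached last.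

Key step: step 6

Remark on the chemistry: oxolane numbering is O1, C2 (aryl), C3 (CH2O), C4 (benzyl), C5 (CH2); the target as drawn is (2R,3S,4S), 2,3-trans/3,4-cis; Ar stands for 3-methoxy-4-(triisopropylsilyloxy)phenyl; the sense of induction in step 5 cannot be derived safely, so the ligand antipode that gives (5S)-7 is assumed (both antipodes are available).

Step 1
Reactants: 1 vanillin (4-hydroxy-3-methoxybenzaldehyde)
Product: 2 3-methoxy-4-(triisopropylsilyloxy)benzaldehyde (ArCHO)
Conditions: TIPSCl, imidazole, DMF, rt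
Reagents that add atoms: triisopropylsilyl chloride, CC(C)[Si](Cl)(C(C)C)C(C)C
Why: Imidazole-promoted silylation of the phenol; the bulky aryl TIPS ether should survive acetalisation, Pd/carbonate, TMSOTf, DBU and borohydride and still leave with fluoride at the end, where hydrogenolysis is ruled out by the cinnamate double bond.

Step 2
Reactants: 2 ArCHO; 3 (Z)-but-2-ene-1,4-diol
Product: 4 2-Ar-4,7-dihydro-1,3-dioxepine
Conditions: PPTS (cat.), toluene, Dean–Stark, reflux
Reagents that add atoms: none
Why: Acid-catalysed acetalisation with azeotropic removal of water, in which the cis geometry of the diol favours closure of the seven-membered ring; no stereocentre arises because the ring has a mirror plane through C2.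

Step 3
Reactants: 2 ArCHO
Product: 5 [3-methoxy-4-(triisopropylsilyloxy)phenyl]methanol (ArCH2OH)
Conditions: NaBH4, MeOH, 0 °C
Reagents that add atoms: none
Why: Plain borohydride reduction of an aromatic aldehyde, to which the silyl ether is inert.

Step 4
Reactants: 5 ArCH2OH
Product: 6 3-methoxy-4-(triisopropylsilyloxy)benzyl trifluoroacetate
Conditions: (CF3CO)2O, pyridine, CH2Cl2, 0 °C; used without chromatography
Reagents that add atoms: trifluoroacetic anhydride, O=C(OC(=O)C(F)(F)F)C(F)(F)F
Why: O-acylation gives a benzylic ester whose C–O bond Pd(0) can ionise to an η3-benzyl complex with a weakly bound counter-ion.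

Step 5
Reactants: 4 2-Ar-4,7-dihydro-1,3-dioxepine (in excess); 6 benzylic trifluoroacetate
Product: 7 (5S)-2-Ar-5-(ArCH2)-4,5-dihydro-1,3-dioxepine (both C2 epimers)
Conditions: Pd(dba)2 (cat.), BINOL-derived phosphoramidite L* (cat.), Li2CO3, THF, 50 °C
Reagents that add atoms: none
Why: Asymmetric Mizoroki–Heck reaction of a benzylic electrophile with a cyclic alkene: the benzyl-Pd species adds syn across C5=C6, C5–H is then anti to Pd so that syn β-hydride elimination can only take C7–H and gives the enol ether, and the chiral ligand chooses between the enantiotopic alkene carbons and thereby sets C5 (S), the C2 epimer mixture being erased in step 6.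

Step 6
Reactants: 7 (5S)-2-Ar-5-(ArCH2)-4,5-dihydro-1,3-dioxepine
Product: 9 (2R,3S,4S)-2-Ar-4-(ArCH2)oxolane-3-carbaldehyde (2,3-cis/3,4-trans), via oxocarbenium enol silane triflate 8 (not isolated)
Conditions: TMSOTf (10 mol %), CH2Cl2, −78 °C; Et3N quench
Reagents that add atoms: none
Why: TMSOTf silylates the enol-ether oxygen O1 of 7, the C2–O1 bond ionises to the aryl-stabilised (E)-oxocarbenium ion tethered to a (Z)-enol silane (8), the enol carbon C6 attacks C2, and loss of the silyl group from the new formyl oxygen returns the catalyst, so that the ring O1–C2–O3–C4–C5–C6–C7 shrinks to the oxolane O3–C4–C5–C6–C2 while C7–O1 is extruded as the formyl group. The closest known reaction type is the Lewis acid mediated [1,3] O-to-C rearrangement (ring contraction) of 4,5-dihydro-1,3-dioxepines to oxolane-3-carbaldehydes, a Petasis–Ferrier-type process that ends in an intramolecular Mukaiyama aldol addition. The one ring closed forms in the 5-(enolexo)-endo-trig mode, which oxocarbenium ions tolerate. New C3 is controlled by the C5 stereocentre of 7: allylic 1,3-strain in the (Z)-enol silane holds C5–H in the enol plane, the tether reaches only the face anti to the benzyl arm, and formyl and benzyl end up trans. New C2 is controlled by the compact, least-motion collapse of the ion pair at −78 °C, which in this reaction class places aryl and formyl cis under kinetic control, so that aryl and benzyl are trans as in the target and only C3 remains to be corrected. The step needs ionisation at O1 and not O3 (the enol oxygen is the better leaving group and O3 cleavage is a reversible dead end), C- over O-recombination (O-return only regenerates 7 with either C2 configuration, which is why both acetal epimers converge) and strict kinetic control, which low temperature, catalytic acid and the amine quench secure against reopening of the electron-rich benzylic C2–O bond.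

Step 7
Reactants: 9 (2R,3S,4S)-aldehyde (2,3-cis/3,4-trans)
Product: 11 [(2R,3S,4S)-2-Ar-4-(ArCH2)oxolan-3-yl]methanol (2,3-trans/3,4-cis), via C3-epimerised aldehyde 10 (not isolated)
Conditions: DBU (0.2 equiv), CH2Cl2, rt, to equilibrium; then MeOH, NaBH4, −20 °C
Reagents that add atoms: none
Why: Base-mediated epimerisation of an α-branched aldehyde touches only C3, because ring opening by β-elimination would be the reverse of a 5-endo-trig oxa-Michael addition and is stereoelectronically slow; the formyl group should settle trans to the ring-bound C2 aryl group at the price of a cis relation to the more flexible C4 CH2Ar arm, and borohydride then freezes this configuration, the minor C3 epimer being removed by chromatography.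

Step 8
Reactants: 12 caffeic acid
Product: 14 (E)-3-[3,4-bis(tert-butyldimethylsilyloxy)phenyl]prop-2-enoic acid, via tris-TBS silyl ester 13 (not isolated)
Conditions: TBSCl, imidazole, DMF, rt; then AcOH–THF–H2O, rt
Reagents that add atoms: tert-butyldimethylsilyl chloride, CC(C)(C)[Si](C)(C)Cl
Why: Exhaustive silylation followed by selective hydrolysis of the far more labile silyl ester leaves the catechol masked and the acid free.

Step 9
Reactants: 11 primary alcohol; 14 protected caffeic acid
Product: 15 fully silylated (2R,3S,4S)-caffeate ester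
Conditions: EDC, DMAP, CH2Cl2, 0 °C to rt
Reagents that add atoms: none
Why: Steglich esterification of the only free hydroxyl group under neutral conditions that touch neither the stereocentres nor the E double bond.

Step 10
Reactants: 15 fully silylated ester
Product: 16 target, [(2R,3S,4S)-2-(4-hydroxy-3-methoxyphenyl)-4-(4-hydroxy-3-methoxybenzyl)oxolan-3-yl]methyl (E)-3-(3,4-dihydroxyphenyl)prop-2-enoate
Conditions: TBAF, AcOH (1:1), THF, 0 °C
Reagents that add atoms: none
Why: Fluoride cleaves all four aryl silyl ethers, and the acetic acid buffer keeps phenoxides from attacking the ester or oxidising while the medium stays too mild to ionise the benzylic C2–O bond.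

**Compound list**
1 | vanillin | COc1cc(C=O)ccc1O | starting material
2 | 3-methoxy-4-(triisopropylsilyloxy)benzaldehyde | COc1cc(C=O)ccc1O[Si](C(C)C)(C(C)C)C(C)C | intermediate
3 | (Z)-but-2-ene-1,4-diol | OC/C=C\CO | starting material
4 | 2-Ar-4,7-dihydro-1,3-dioxepine | COc1cc(C2OCC=CCO2)ccc1O[Si](C(C)C)(C(C)C)C(C)C | intermediate
5 | [3-methoxy-4-(triisopropylsilyloxy)phenyl]methanol | COc1cc(CO)ccc1O[Si](C(C)C)(C(C)C)C(C)C | intermediate
6 | 3-methoxy-4-(triisopropylsilyloxy)benzyl trifluoroacetate | COc1cc(COC(=O)C(F)(F)F)ccc1O[Si](C(C)C)(C(C)C)C(C)C | intermediate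
7 | (5S)-2-Ar-5-(ArCH2)-4,5-dihydro-1,3-dioxepine, C2 epimers (C2 left open) | COc1cc(C[C@@H]2COC(c3ccc(O[Si](C(C)C)(C(C)C)C(C)C)c(OC)c3)OC=C2)ccc1O[Si](C(C)C)(C(C)C)C(C)C | intermediate
8 | (E)-oxocarbenium (Z)-enol silane triflate ion pair | COc1cc(C[C@@H](/C=C\O[Si](C)(C)C)C/[O+]=C/c2ccc(O[Si](C(C)C)(C(C)C)C(C)C)c(OC)c2)ccc1O[Si](C(C)C)(C(C)C)C(C)C.[O-]S(=O)(=O)C(F)(F)F | intermediate
9 | (2R,3S,4S)-2-Ar-4-(ArCH2)oxolane-3-carbaldehyde, 2,3-cis/3,4-trans | COc1cc(C[C@@H]2CO[C@@H](c3ccc(O[Si](C(C)C)(C(C)C)C(C)C)c(OC)c3)[C@H]2C=O)ccc1O[Si](C(C)C)(C(C)C)C(C)C | intermediate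
10 | (2R,3R,4S)-2-Ar-4-(ArCH2)oxolane-3-carbaldehyde, 2,3-trans/3,4-cis | COc1cc(C[C@@H]2CO[C@@H](c3ccc(O[Si](C(C)C)(C(C)C)C(C)C)c(OC)c3)[C@@H]2C=O)ccc1O[Si](C(C)C)(C(C)C)C(C)C | intermediate
11 | [(2R,3S,4S)-2-Ar-4-(ArCH2)oxolan-3-yl]methanol | COc1cc(C[C@@H]2CO[C@@H](c3ccc(O[Si](C(C)C)(C(C)C)C(C)C)c(OC)c3)[C@@H]2CO)ccc1O[Si](C(C)C)(C(C)C)C(C)C | intermediate
12 | caffeic acid | OC(=O)/C=C/c1ccc(O)c(O)c1 | starting material
13 | tert-butyldimethylsilyl (E)-3-[3,4-bis(tert-butyldimethylsilyloxy)phenyl]prop-2-enoate | CC(C)(C)[Si](C)(C)OC(=O)/C=C/c1ccc(O[Si](C)(C)C(C)(C)C)c(O[Si](C)(C)C(C)(C)C)c1 | intermediate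
14 | (E)-3-[3,4-bis(tert-butyldimethylsilyloxy)phenyl]prop-2-enoic acid | OC(=O)/C=C/c1ccc(O[Si](C)(C)C(C)(C)C)c(O[Si](C)(C)C(C)(C)C)c1 | intermediate
15 | fully silylated caffeate ester | COc1cc(C[C@@H]2CO[C@@H](c3ccc(O[Si](C(C)C)(C(C)C)C(C)C)c(OC)c3)[C@@H]2COC(=O)/C=C/c2ccc(O[Si](C)(C)C(C)(C)C)c(O[Si](C)(C)C(C)(C)C)c2)ccc1O[Si](C(C)C)(C(C)C)C(C)C | intermediate
16 | CNP0132883.1 | COc1cc(C[C@@H]2CO[C@@H](c3ccc(O)c(OC)c3)[C@@H]2COC(=O)/C=C/c2ccc(O)c(O)c2)ccc1O | target

**Total step count:** 10.
**Longest linear sequence:** 8 steps (1, 3, 4, 5, 6, 7, 9, 10).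

**Steps most likely to fail**

**Step 5.** What may go wrong:
- Insertion of the benzyl-palladium species into the unactivated seven-membered alkene may be slow.
- The electron-rich ester 6 may solvolyse or alkylate itself.
- The enol ether formed may be benzylated a second time.
- Discrimination of the enantiotopic alkene carbons may be weak.

The fallback separates C–C bond formation from the creation of the stereocentre. It sets out from 2 and 6 and returns at 7.
- 2-Butyne-1,4-diol is hydrostannylated syn (Bu3SnH, Pd(PPh3)4 cat.) to (E)-2-(tributylstannyl)but-2-ene-1,4-diol F1.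
- F1 is acetalised with 2 (PPTS, toluene) to 2-Ar-5-(tributylstannyl)-4,7-dihydro-1,3-dioxepine F2.
- A Stille-type coupling of F2 with 6 gives racemic 2-Ar-5-(ArCH2)-4,7-dihydro-1,3-dioxepine F3.
- A chiral nickel hydride (NiBr2/Me-DuPHOS, LiBHEt3 cat., THF) moves the double bond of F3 from C5=C6 to C6=C7. Hydrogen is delivered to C5 under catalyst control, which gives (5S)-7 as its C2 epimers.

**Step 6.** What may go wrong:
- The acetal configuration may not be lost completely, so that the cis-configured acetal leaks into the series with aryl and benzyl cis.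
- The very electron-rich benzylic centre may ionise reversibly, which would drain the kinetic aldehyde towards the all-trans isomer or into Friedel–Crafts capture by the pendant arene.

The fallback uses the acetal centre as a stereochemical relay and does not erase it. It sets out from 7 and returns at 9.
- The C2 epimers are separated on base-washed silica.
- Only the diequatorial (2R,5S)-trans-2-Ar-5-(ArCH2)-4,5-dihydro-1,3-dioxepine F4 is rearranged.
- The rearrangement is run in a non-polar medium (TMSOTf, toluene–hexane, −78 °C), where the contact ion pair should collapse with retention at C2.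
- The trans relation of aryl and benzyl in F4 is then carried stereospecifically into 9 by the same seven-to-five ring contraction.

**Step 7.** What may go wrong:
- The C3 equilibrium may lie less far on the desired side than hoped.
- β-Elimination and re-addition of the ring oxygen may scramble C2.
- The aldehyde may self-condense under base.

The fallback moves the equilibration to the ester level, where both epimers are stable to chromatography and can be recycled. It sets out from 9 and returns at 11.
- Pinnick oxidation of 9 gives (2R,3S,4S)-2-Ar-4-(ArCH2)oxolane-3-carboxylic acid F5.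
- TMSCHN2 converts F5 into its methyl ester F6.
- DBU in hot toluene equilibrates F6 with the (2R,3R,4S)-methyl ester F7 (2,3-trans/3,4-cis). The bulkier ester group should discriminate more strongly against the neighbouring aryl group.
- Recovered F6 is resubmitted to the equilibration.
- DIBAL-H reduces F7 to 11.

**Further compounds**
F1 | step 5 | (E)-2-(tributylstannyl)but-2-ene-1,4-diol | OC/C=C(\CO)[Sn](CCCC)(CCCC)CCCC
F2 | step 5 | 2-Ar-5-(tributylstannyl)-4,7-dihydro-1,3-dioxepine (racemic) | COc1cc(C2OCC=C([Sn](CCCC)(CCCC)CCCC)CO2)ccc1O[Si](C(C)C)(C(C)C)C(C)C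
F3 | step 5 | 2-Ar-5-(ArCH2)-4,7-dihydro-1,3-dioxepine (racemic) | COc1cc(CC2=CCOC(c3ccc(O[Si](C(C)C)(C(C)C)C(C)C)c(OC)c3)OC2)ccc1O[Si](C(C)C)(C(C)C)C(C)C
F4 | step 6 | (2R,5S)-trans-2-Ar-5-(ArCH2)-4,5-dihydro-1,3-dioxepine | COc1cc(C[C@@H]2CO[C@@H](c3ccc(O[Si](C(C)C)(C(C)C)C(C)C)c(OC)c3)OC=C2)ccc1O[Si](C(C)C)(C(C)C)C(C)C
F5 | step 7 | (2R,3S,4S)-2-Ar-4-(ArCH2)oxolane-3-carboxylic acid | COc1cc(C[C@@H]2CO[C@@H](c3ccc(O[Si](C(C)C)(C(C)C)C(C)C)c(OC)c3)[C@H]2C(=O)O)ccc1O[Si](C(C)C)(C(C)C)C(C)C
F6 | step 7 | methyl (2R,3S,4S)-2-Ar-4-(ArCH2)oxolane-3-carboxylate | COc1cc(C[C@@H]2CO[C@@H](c3ccc(O[Si](C(C)C)(C(C)C)C(C)C)c(OC)c3)[C@H]2C(=O)OC)ccc1O[Si](C(C)C)(C(C)C)C(C)C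
F7 | step 7 | methyl (2R,3R,4S)-2-Ar-4-(ArCH2)oxolane-3-carboxylate | COc1cc(C[C@@H]2CO[C@@H](c3ccc(O[Si](C(C)C)(C(C)C)C(C)C)c(OC)c3)[C@@H]2C(=O)OC)ccc1O[Si](C(C)C)(C(C)C)C(C)C
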